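The question is which of two flasks with the same charge ends with the higher excess of left-handed product: Monday's, stopped at 2.5 h, or Thursday's, stopped at 5.0 h.

all flasks: precatalyst 40 µM

| run | left-handed substrate | right-handed substrate | coupling partner | remark | time |
|---|---|---|---|---|---|
| alder | 20 mM | 20 mM | 27 mM | run made earlier |  |
| ash | 20 mM | 20 mM | 60 mM | run made earlier |  |
| cedar | 10 mM | 10 mM | 40 mM | run made earlier |  |
| Thursday's | 20 mM | 20 mM | 40.0 mM |  | 5.0 h |
| Monday's | 20 mM | 20 mM | 40.0 mM |  | 2.5 h |

| run | time / h | left-handed product / % | right-handed product / % |
|---|---|---|---|
| alder | 0.500 | 2.1 | 0.4 |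
| alder | 0.833 | 4.2 | 0.8 |
| alder | 1.33 | 9.4 | 3.2 |
| alder | 2.00 | 16.5 | 7.2 |
| alder | 4.00 | 27.9 | 11.2 |
| alder | 6.00 | 33.4 | 15.4 |
| ash | 0.417 | 6.4 | 2.3 |
| ash | 1.33 | 27.7 | 12.1 |
| ash | 2.00 | 37.7 | 19.4 |
| ash | 3.00 | 44.6 | 25.7 |
| ash | 5.00 | 49.1 | 34.4 |
| ash | 6.00 | 49.4 | 36.8 |
| cedar | 0.500 | 4.6 | 2.2 |
| cedar | 1.50 | 20.2 | 9.0 |
| cedar | 3.00 | 38.7 | 18.8 |
| cedar | 4.00 | 43.7 | 23.6 |
| cedar | 6.00 | 47.6 | 32.9 |

(each reading ± 0.5 percentage points)

* which of the two ends with the higher excess of left-handed product over right-handed product in the product ("neither" if they lie within 2 percentage points) (Thursday's / Monday's / neither)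
* excess of left-handed product over right-handed product in the product at the end, Thursday's
* excess of left-handed product over right-handed product in the product at the end, Monday's

- catalyst is single-handed; left-handed substrate and right-handed substrate are mirror images of each other, charged as a racemate, each of them at the stated concentration
- the earlier runs were read with a standard deviation of 0.5 percentage points
- steps that have been proposed: coupling partner + catalyst + left-handed substrate -> catalyst + left-handed product; catalyst <-> dormant form; coupling partner + catalyst + right-handed substrate -> catalyst + right-handed product; coupling partner + precatalyst -> catalyst + spent reagent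
- an excess is the difference of the two amounts in percent of their sum
- an excess is below zero if the other one leads

One thing in the ash run looks contradictory. The single-handed catalyst seems to keep a steady preference, yet the excess in the product falls from 47.1% at 0.417 h to 26.9% at 3.00 h. I test the preference with the ash reading at 3.00 h, which gives 3.08 for the selectivity factor, the logarithm of the fraction of left-handed substrate remaining over the same logarithm for the right-handed substrate. The first ash reading gives 2.91, about the same.

Within the scatter of these two ash readings the preference holds, and the contradiction clears once I weigh it by what remains. At 3.00 h the ash run keeps 10.8% of its left-handed substrate and 48.6% of its right-handed substrate, so left-handed product forms at 0.684 times the rate of right-handed product, and the late product dilutes the excess.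

This gives a rule for equal charges of the two substrates at a fixed factor: the fraction of right-handed substrate remaining is the left-handed fraction raised to one over the factor, and the excess is the difference of the two fractions consumed over their sum. Thursday's flask is Monday's carried further, so I expect Monday's to stand higher.

The forecast says Monday's, with 38.5% for Monday's and 30% for Thursday's, on the ground that “Excess therefore depends only on conversion”.

The flask gives Monday's, at 39.4% against 30.5% for Thursday's. Its steps are these:

    coupling partner + catalyst + left-handed substrate → catalyst + left-handed product (k = 20400 L² mol⁻² min⁻¹)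
    catalyst ⇌ dormant form (K = 0.950, k = 0.00680 min⁻¹)
    coupling partner + catalyst + right-handed substrate → catalyst + right-handed product (k = 6720 L² mol⁻² min⁻¹)
    coupling partner + precatalyst → catalyst + spent reagent (k = 0.165 L mol⁻¹ min⁻¹)

Monday's flask keeps 40% of its left-handed substrate at 2.50 h, and Thursday's keeps 17% at 5.00 h. Put into the rule with my factor, Thursday's 17% gives 31.0%. A neighbour of Thursday's, charged with 68 mM of coupling partner, keeps 1.3% of its left-handed substrate, for which the rule gives 13.3%, and that neighbour ends at 13.0%.

(The numbers in the tables were computed with made-up constants, and the scatter is random.)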